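## Analysis of the target

The target is an achiral depside: two benzene rings joined by one aryl ester, with no stereocentre. Ring A (the acyl ring, numbered C1 to C6) is hexasubstituted: C1 carries the ester carbonyl, C2 an OH, C3 the formyl group, C4 an OH, C5 an OH and C6 a methyl group. Ring B (C1' to C6') is methyl 2,4-dihydroxy-3,6-dimethylbenzoate acylated at O4'; C5' is its only C–H. The sensitive groups are the aryl ester (base, nucleophiles, acyl migration to a neighbouring phenol), the methyl ester, the salicylaldehyde, and the 2,4,5-trihydroxy pattern of ring A, which is oxidation-prone because O2/O5 are para and O4/O5 ortho. The difficulty is ring A: six different substituents in a fixed order, and a carboxyl carbon flanked by C2–OH and C6–CH3, so the classical esterification needs a hindered, fully protected acid that is itself long to make.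

The feature that invites the chosen move is this. C1 and C6 of ring A carry a carboxyl carbon and a methyl group on adjacent carbons, the pattern of the two sp carbons of a but-2-ynoate. C2, C4 and C5 carry oxygen, with C3 between two of them, the pattern of C1, C3 and C4 of the dienolate of a 4-alkoxy-3-oxobutanoate. Ring A can therefore be closed from these two open-chain pieces by forming C1–C2 and C5–C6, with the but-2-ynoate already in place as the ester of ring B.

## Retrosynthetic reasoning

**12 to 11.** The O5–benzyl bond is cut last. A benzyl ether on O5 is the one protecting group the route needs: it comes in with the open-chain diene precursor 4, survives the ring construction and the formylation, and can be removed by a Lewis acid at low temperature without touching either ester.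

**11 to 10.** The C3–CHO bond is cut. C3 is the only unsubstituted carbon of ring A and lies between two free phenols, so an electrophilic formylation has a single, strongly activated site. Doing it after the ring construction keeps the aldehyde away from the silyl ketene acetal chemistry.

**10 to 3 and 7 (key disconnection).** Ring A is cut at C1–C2 and C5–C6. This leaves C1/C6 as the alkyne carbons of 3, in which the depside ester is already in place, and C2–C5 as the diene 7. The forward reaction must be a regioselective [4+2] cycloaddition that joins the ketene-acetal carbon of 7 to the ester-bearing carbon of the alkyne, followed by aromatisation with loss of the ethoxy and silyl groups. What is gained: five of the six substituents of ring A are set in one operation, and the hindered esterification is avoided because the ester is formed on the unhindered acid 1.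

**7 to 5 to 4.** The diene is the bis-silyl dienol ether of the commercial keto ester 4, made by O-silylation to 5 and γ-deprotonation and silylation via 6. The O–Si bonds are cut here because this is the standard, regiodefined access to such dienes.

**3 to 1 and 2.** The C(=O)–O4' bond of 3 is cut. The acid 1 is unhindered and 2 is commercial; O4' is the only phenol of 2 not locked in a hydrogen bond and not flanked on both sides.

## Alternatives that were turned down

**Alternative 1:** (textbook) Cut the depside C(=O)–O4' bond of the finished skeleton. Forward: the protected acid 4,5-bis(benzyloxy)-3-formyl-2-hydroxy-6-methylbenzoic acid (A1) is activated (trifluoroacetic anhydride or a carbodiimide) and joined to 2 to give the dibenzyl depside A2, which is debenzylated. Turned down because A1 is not a simple compound. It needs, from a plain resorcylate ester, a C3 formylation, a separate C5 oxygenation, two benzylations and the saponification of an ester flanked by two ortho substituents. The union then joins a di-ortho-substituted acid to a phenol. Every substituent of ring A is installed one at a time, and the route is about half as long again as the one chosen.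

**Alternative 2:** Cut ring A at the same two bonds but stepwise, as a squarate-derived ring expansion. Forward: the (E)-3-iodobut-2-enoate of 2 (A3) is metallated and added to a 3-alkoxycyclobutenedione to give the 4-alkenyl-4-hydroxycyclobutenone A4. Thermolysis (electrocyclic opening to a dienylketene, then closure) gives the hydroquinone depside A5, which is formylated and dealkylated. Turned down because the risk sits outside the key step. The nucleophile must be an alkenyl metal that carries an aryl ester, and it must be the (E) isomer: the more accessible (Z) isomer would put the new alkoxide next to the ester and lactonise with loss of the phenoxide of 2. Access to A3 adds tin or boron steps, and the route is two steps longer.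

**Alternative 3:** Cut the depside C–O bond and C1–C6 of ring A, as in a biomimetic polyketide cyclisation. Forward: the diketo-dioxinone A6 is heated with 2; the acylketene is trapped at O4' to give the triketo ester A7, whose C2 carbanion closes onto the methyl ketone and aromatises to 10. Turned down because A7 is an aryl β-keto ester with an enolisable 5-ketone. Six-membered lactonisation to a pyranone, with expulsion of the phenoxide of 2, is an intramolecular acyl substitution on an activated ester and should compete with the aldol closure onto a ketone hindered by the benzyloxy-bearing carbon. The 2-alkoxy-1,3-diketone is also open to retro-Claisen cleavage, and A6 itself costs three to four steps.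

Key step: step 4

Remark on the chemistry: 1, 2 and 4 are taken as commercial. The double-bond geometries drawn for 5, 6 and 7 are the expected major ones and do not survive into the product. Intermediate 9 is a mixture of racemic diastereomers whose sp3 centres are lost on aromatisation.

## Steps

**Step 1**
Reactants: 1 but-2-ynoic acid; 2 methyl 2,4-dihydroxy-3,6-dimethylbenzoate
Product: 3 methyl 4-(but-2-ynoyloxy)-2-hydroxy-3,6-dimethylbenzoate
Conditions: N,N'-dicyclohexylcarbodiimide, 4-(dimethylamino)pyridine (5 mol%), CH2Cl2, −20 → 0 °C
Reagents that add atoms: none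
Why: Steglich esterification of an unhindered acid; O2' is hydrogen-bonded to the methyl ester and flanked by two substituents, so acylation should occur at O4' only, and the low temperature and small amount of nucleophilic catalyst should keep conjugate addition to the ynoate down.

**Step 2**
Reactants: 4 ethyl 4-(benzyloxy)-3-oxobutanoate
Product: 5 ethyl (2Z)-4-(benzyloxy)-3-[(trimethylsilyl)oxy]but-2-enoate
Conditions: Me3SiCl, Et3N, hexane, rt; filtration, concentration
Reagents that add atoms: chlorotrimethylsilane, C[Si](C)(C)Cl
Why: O-silylation of the enol of a β-keto ester; it blocks the α-position so that the next deprotonation can only take place at the γ-carbon.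

**Step 3**
Reactants: 5 ethyl (2Z)-4-(benzyloxy)-3-[(trimethylsilyl)oxy]but-2-enoate
Product: 7 (1Z,3Z)-4-(benzyloxy)-1-ethoxy-1,3-bis[(trimethylsilyl)oxy]buta-1,3-diene, via lithium dienolate 6 (not isolated)
Conditions: LiN(iPr)2, THF, −78 °C; Me3SiCl, −78 °C → rt; non-aqueous work-up, used crude
Reagents that add atoms: chlorotrimethylsilane, C[Si](C)(C)Cl
Why: γ-Deprotonation of the silyl enol ether gives the extended ester enolate 6, which is silylated on oxygen to the 1,3-bis(silyloxy) ketene-acetal diene; the benzyloxy group is expected to lie on the outer side of the diene terminus, so the s-cis conformer stays accessible.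

**Step 4**
Reactants: 3 methyl 4-(but-2-ynoyloxy)-2-hydroxy-3,6-dimethylbenzoate; 7 (1Z,3Z)-4-(benzyloxy)-1-ethoxy-1,3-bis[(trimethylsilyl)oxy]buta-1,3-diene
Product: 10 methyl 4-{[5-(benzyloxy)-2,4-dihydroxy-6-methylbenzoyl]oxy}-2-hydroxy-3,6-dimethylbenzoate, via silyl ether 8 (not isolated), via cycloadduct 9 (not isolated)
Conditions: MeC(OSiMe3)=NSiMe3 (BSA), PhMe, 60 °C; then 7, 100 °C; then 1 M HCl, THF, rt
Reagents that add atoms: none
Why: A normal-electron-demand Diels–Alder reaction between the electron-rich diene 7 and the ynoate 8, followed by aromatisation; the closest known reaction type is the cycloaddition of 1,1,3-trioxygenated butadienes to 2-alkynoates, which gives 6-alkyl-2,4-dioxygenated benzoates. Ring A is closed as a six-membered carbocycle in a concerted, asynchronous [4+2] mode that forms C5–C6 and C1–C2 (a Mukaiyama–Michael addition followed by closure at the ketene-acetal carbon would give the same connectivity). The selectivity needed is regiochemical: the three oxygen donors at C1 and C3 of 7 put the largest HOMO coefficient on its C4, and the ester puts the largest LUMO coefficient on the methyl-bearing carbon of 8. The benzyloxy carbon therefore bonds to the methyl-bearing carbon (C5–C6) and the ketene-acetal carbon to the ester-bearing carbon (C1–C2), which places every substituent of ring A. The two sp3 carbons of 9 are transient and no stereocentre survives. Aqueous acid hydrolyses the mixed silyl ketal at C2 to a ketone with loss of ethanol and cleaves the silyl enol ether at C4; the resulting dione is a keto tautomer of the arene and enolises. Since only hydrogen can leave C5, the benzyloxy group is retained. Silylation of O2' beforehand removes the one acidic proton that would protodesilylate 7, and both esters are inert to the neutral thermal conditions.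

**Step 5**
Reactants: 10 methyl 4-{[5-(benzyloxy)-2,4-dihydroxy-6-methylbenzoyl]oxy}-2-hydroxy-3,6-dimethylbenzoate
Product: 11 methyl 4-{[5-(benzyloxy)-3-formyl-2,4-dihydroxy-6-methylbenzoyl]oxy}-2-hydroxy-3,6-dimethylbenzoate
Conditions: Cl2CHOMe, TiCl4, CH2Cl2, −78 → 0 °C; then 1 M HCl
Reagents that add atoms: dichloromethyl methyl ether, COC(Cl)Cl; water, O
Why: Rieche formylation; C3 is the only free carbon of ring A and lies between two titanium-bound phenoxides that direct the electrophile ortho, whereas C5' of ring B is para to its phenol and sits on a less electron-rich ring, so attack should occur at C3 only.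

**Step 6**
Reactants: 11 methyl 4-{[5-(benzyloxy)-3-formyl-2,4-dihydroxy-6-methylbenzoyl]oxy}-2-hydroxy-3,6-dimethylbenzoate
Product: 12 methyl 4-[(3-formyl-2,4,5-trihydroxy-6-methylbenzoyl)oxy]-2-hydroxy-3,6-dimethylbenzoate
Conditions: BCl3, C6HMe5, CH2Cl2, −78 °C; then H2O
Reagents that add atoms: none
Why: Lewis-acid debenzylation of an aryl benzyl ether with pentamethylbenzene as a non-basic scavenger for the benzyl cation; at −78 °C the methyl ester, the aryl ester and the aldehyde should not react, and the acidic, non-oxidising conditions suit the trihydroxyarene.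

## Compound list

1 | but-2-ynoic acid | CC#CC(=O)O | starting material
2 | methyl 2,4-dihydroxy-3,6-dimethylbenzoate | COC(=O)c1c(C)cc(O)c(C)c1O | starting material
3 | methyl 4-(but-2-ynoyloxy)-2-hydroxy-3,6-dimethylbenzoate | COC(=O)c1c(C)cc(OC(=O)C#CC)c(C)c1O | intermediate
4 | ethyl 4-(benzyloxy)-3-oxobutanoate | CCOC(=O)CC(=O)COCc1ccccc1 | starting material
5 | ethyl (2Z)-4-(benzyloxy)-3-[(trimethylsilyl)oxy]but-2-enoate | CCOC(=O)/C=C(\O[Si](C)(C)C)COCc1ccccc1 | intermediate
6 | lithium (1E,3Z)-4-(benzyloxy)-1-ethoxy-3-[(trimethylsilyl)oxy]buta-1,3-dien-1-olate | [Li+].CCO/C([O-])=C/C(O[Si](C)(C)C)=C/OCc1ccccc1 | intermediate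
7 | (1Z,3Z)-4-(benzyloxy)-1-ethoxy-1,3-bis[(trimethylsilyl)oxy]buta-1,3-diene | CCO/C(O[Si](C)(C)C)=C/C(O[Si](C)(C)C)=C/OCc1ccccc1 | intermediate
8 | methyl 4-(but-2-ynoyloxy)-3,6-dimethyl-2-[(trimethylsilyl)oxy]benzoate | COC(=O)c1c(C)cc(OC(=O)C#CC)c(C)c1O[Si](C)(C)C | intermediate
9 | methyl 4-{[3-(benzyloxy)-6-ethoxy-2-methyl-4,6-bis(trimethylsilyloxy)cyclohexa-1,4-diene-1-carbonyl]oxy}-3,6-dimethyl-2-(trimethylsilyloxy)benzoate (mixture of racemic diastereomers) | COC(=O)c1c(C)cc(OC(=O)C2=C(C)C(OCc3ccccc3)C(O[Si](C)(C)C)=CC2(OCC)O[Si](C)(C)C)c(C)c1O[Si](C)(C)C | intermediate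
10 | methyl 4-{[5-(benzyloxy)-2,4-dihydroxy-6-methylbenzoyl]oxy}-2-hydroxy-3,6-dimethylbenzoate | COC(=O)c1c(C)cc(OC(=O)c2c(C)c(OCc3ccccc3)c(O)cc2O)c(C)c1O | intermediate
11 | methyl 4-{[5-(benzyloxy)-3-formyl-2,4-dihydroxy-6-methylbenzoyl]oxy}-2-hydroxy-3,6-dimethylbenzoate | COC(=O)c1c(C)cc(OC(=O)c2c(C)c(OCc3ccccc3)c(O)c(C=O)c2O)c(C)c1O | intermediate
12 | methyl 4-[(3-formyl-2,4,5-trihydroxy-6-methylbenzoyl)oxy]-2-hydroxy-3,6-dimethylbenzoate | COC(=O)c1c(C)cc(OC(=O)c2c(C)c(O)c(O)c(C=O)c2O)c(C)c1O | target

## Step count and least certain steps

Total step count: 6. Longest linear sequence: 5 steps (4 → 5 → 7 → 10 → 11 → 12).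

**Step 4 (key step).** Most likely to go wrong: the cycloaddition to a β-methyl-substituted ynoate is slow, and thermal decay of the diene (silyl migration, protodesilylation) may outrun it. A second possibility is aromatisation in the flask by loss of the silyloxy instead of the ethoxy group, which would leave O2 as an ethyl ether.

Fallback, from 2 back to 10, with a more reactive dienophile of another class. 2 is esterified with but-3-ynoic acid (carbodiimide, CH2Cl2, 0 °C) to methyl 4-(but-3-ynoyloxy)-2-hydroxy-3,6-dimethylbenzoate F1. Et3N isomerises this to the allenic ester methyl 4-(buta-2,3-dienoyloxy)-2-hydroxy-3,6-dimethylbenzoate F2. F2 is silylated in the flask to its trimethylsilyl ether F3. The ester-conjugated double bond of the allene, with an unhindered sp carbon as the electrophilic terminus, should add 7 between room temperature and 60 °C with the same regiochemistry, to give the methylidene cycloadduct F4. Acid work-up hydrolyses the ketal and silyl ethers and moves the exocyclic double bond into the ring, which gives 10 without any oxidation.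

**Step 5.** Most likely to go wrong: loss of ring selectivity (attack at C5' of ring B), or Lewis-acid-induced acyl migration or cleavage at the depside ester while three phenols are bound to titanium.

Fallback, from 10 back to 11, bringing the carbon in at the alcohol oxidation level under non-Lewis-acidic conditions. PhB(OH)2, paraformaldehyde and catalytic propionic acid in refluxing toluene should give, by boronate-templated ortho-hydroxymethylation at C3, the cyclic phenylboronate (a 2-phenyl-4H-1,3,2-benzodioxaborin fused at C3/C4 of ring A) F5. Transesterification with 2,2-dimethylpropane-1,3-diol frees the 3-(hydroxymethyl) compound F6. MnO2 in CH2Cl2 oxidises this ortho-hydroxybenzyl alcohol to 11.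

**Step 6.** Most likely to go wrong: attack of the Lewis acid elsewhere (cleavage of the aryl ester or the methyl ester through chelation with the neighbouring phenols), or oxidation of the trihydroxyarene during work-up.

Fallback, from 10 to 12, removing the benzyl group before the aldehyde exists so that a reductive method can be used. Hydrogenolysis of 10 (H2, Pd/C, EtOAc) gives methyl 2-hydroxy-3,6-dimethyl-4-[(2,4,5-trihydroxy-6-methylbenzoyl)oxy]benzoate F7, which is handled under argon. Rieche formylation of F7 (Cl2CHOMe, TiCl4, CH2Cl2, −78 → 0 °C), again at the only free carbon of ring A, gives 12 directly.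

## Further compounds

F1 | step 4 | methyl 4-(but-3-ynoyloxy)-2-hydroxy-3,6-dimethylbenzoate | COC(=O)c1c(C)cc(OC(=O)CC#C)c(C)c1O
F2 | step 4 | methyl 4-(buta-2,3-dienoyloxy)-2-hydroxy-3,6-dimethylbenzoate | COC(=O)c1c(C)cc(OC(=O)C=C=C)c(C)c1O
F3 | step 4 | methyl 4-(buta-2,3-dienoyloxy)-3,6-dimethyl-2-[(trimethylsilyl)oxy]benzoate | COC(=O)c1c(C)cc(OC(=O)C=C=C)c(C)c1O[Si](C)(C)C
F4 | step 4 | methyl 4-{[3-(benzyloxy)-6-ethoxy-2-methylidene-4,6-bis(trimethylsilyloxy)cyclohex-4-ene-1-carbonyl]oxy}-3,6-dimethyl-2-(trimethylsilyloxy)benzoate (mixture of racemic diastereomers) | COC(=O)c1c(C)cc(OC(=O)C2C(=C)C(OCc3ccccc3)C(O[Si](C)(C)C)=CC2(OCC)O[Si](C)(C)C)c(C)c1O[Si](C)(C)C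
F5 | step 5 | methyl 4-{[6-(benzyloxy)-8-hydroxy-5-methyl-2-phenyl-4H-1,3,2-benzodioxaborin-7-carbonyl... (ring A of 10 with O4–B(Ph)–O–CH2–C3 bridge)]oxy}-2-hydroxy-3,6-dimethylbenzoate | COC(=O)c1c(C)cc(OC(=O)c2c(C)c(OCc3ccccc3)c3OB(c4ccccc4)OCc3c2O)c(C)c1O
F6 | step 5 | methyl 4-{[5-(benzyloxy)-2,4-dihydroxy-3-(hydroxymethyl)-6-methylbenzoyl]oxy}-2-hydroxy-3,6-dimethylbenzoate | COC(=O)c1c(C)cc(OC(=O)c2c(C)c(OCc3ccccc3)c(O)c(CO)c2O)c(C)c1O
F7 | step 6 | methyl 2-hydroxy-3,6-dimethyl-4-[(2,4,5-trihydroxy-6-methylbenzoyl)oxy]benzoate | COC(=O)c1c(C)cc(OC(=O)c2c(C)c(O)c(O)cc2O)c(C)c1O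
A1 | alternative 1 | 4,5-bis(benzyloxy)-3-formyl-2-hydroxy-6-methylbenzoic acid | Cc1c(C(=O)O)c(O)c(C=O)c(OCc2ccccc2)c1OCc1ccccc1
A2 | alternative 1 | methyl 4-{[4,5-bis(benzyloxy)-3-formyl-2-hydroxy-6-methylbenzoyl]oxy}-2-hydroxy-3,6-dimethylbenzoate | COC(=O)c1c(C)cc(OC(=O)c2c(C)c(OCc3ccccc3)c(OCc3ccccc3)c(C=O)c2O)c(C)c1O
A3 | alternative 2 | methyl 2-hydroxy-4-{[(2E)-3-iodobut-2-enoyl]oxy}-3,6-dimethylbenzoate | COC(=O)c1c(C)cc(OC(=O)/C=C(\C)I)c(C)c1O
A4 | alternative 2 | methyl 2-hydroxy-4-{[(2E)-3-(1-hydroxy-2-isopropoxy-4-oxocyclobut-2-en-1-yl)but-2-enoyl]oxy}-3,6-dimethylbenzoate (racemic) | COC(=O)c1c(C)cc(OC(=O)/C=C(\C)C2(O)C(OC(C)C)=CC2=O)c(C)c1O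
A5 | alternative 2 | methyl 4-[(2,5-dihydroxy-4-isopropoxy-6-methylbenzoyl)oxy]-2-hydroxy-3,6-dimethylbenzoate | COC(=O)c1c(C)cc(OC(=O)c2c(C)c(O)c(OC(C)C)cc2O)c(C)c1O
A6 | alternative 3 | 6-[3-(benzyloxy)-2,4-dioxopentyl]-2,2-dimethyl-4H-1,3-dioxin-4-one (racemic) | CC(=O)C(OCc1ccccc1)C(=O)CC1=CC(=O)OC(C)(C)O1
A7 | alternative 3 | methyl 4-{[6-(benzyloxy)-3,5,7-trioxooctanoyl]oxy}-2-hydroxy-3,6-dimethylbenzoate (racemic) | COC(=O)c1c(C)cc(OC(=O)CC(=O)CC(=O)C(OCc2ccccc2)C(C)=O)c(C)c1O
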